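**Plan**

Benzofuranone numbering is used: O1, C2 (O–CH), C3 (CH2), C3a (quaternary), C4 (ketone), C5 (acyl-bearing), C6 (enol), C7 (prenyl-bearing), C7a (enol-ether carbon).
Retrosynthesis: cut the O–Si bond of a tertiary silyl ether, then the two C–prenyl bonds at C3a and C7, then the O1–C2 bond of the dihydrofuran, and last the ring–prenyl and ring–acyl bonds of an acylphloroglucinol.
Enabling feature: the carbocycle C3a–C4–C5–C6–C7–C7a is the dienone form of an acylphloroglucinol. C3a is its only sp3 carbon and also the fusion atom of the ring O1–C2–C3–C3a–C7a, and its prenyl group is trans to the hydroxyisopropyl group on C2.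
Forward: acylate phloroglucinol, C-prenylate once, acetylate, epoxidise the side chain, close the dihydrofuran (the only ring formed), silylate the tertiary alcohol, add two prenyl groups in one flask (C7, then C3a with dearomatisation), desilylate.
Stereochemistry: C2 (S) comes from a Shi epoxidation to the (R)-epoxide and a 5-exo opening with inversion; C3a (S) comes from prenylation of the flat aromatic ring anti to the C2 substituent.

Key step: step 7

Remark: the target is handled as the drawn 6-hydroxy-4-oxo enol tautomer, (2S,3aS); the tautomers of the β-triketone are taken as one compound.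

**Route**

Step 1
Reactants: 1 phloroglucinol; 2 isovaleryl chloride (3-methylbutanoyl chloride)
Product: 3 1-(2,4,6-trihydroxyphenyl)-3-methylbutan-1-one
Conditions: AlCl3 (3.5 equiv), PhNO2–CH2Cl2, 0 → 50 °C; aq. HCl
Reagents that add atoms: none
Why: Friedel–Crafts acylation of the strongly activated arene should stop at the monoketone because the product is deactivated and held by AlCl3 as a chelate.

Step 2
Reactants: 3 1-(2,4,6-trihydroxyphenyl)-3-methylbutan-1-one; 4 prenyl bromide (1-bromo-3-methylbut-2-ene)
Product: 5 1-[2,4,6-trihydroxy-3-(3-methylbut-2-en-1-yl)phenyl]-3-methylbutan-1-one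
Conditions: 4 (0.9 equiv), 5% aq. KOH, 0 °C; aq. HCl
Reagents that add atoms: none
Why: C-alkylation of a phloroglucinol phenoxide (SN2 at the allylic bromide) is favoured in water, where the oxygens are hydrogen-bonded, the two free ring positions are equivalent, and the deficit of bromide holds back a second alkylation.

Step 3
Reactants: 5 1-[2,4,6-trihydroxy-3-(3-methylbut-2-en-1-yl)phenyl]-3-methylbutan-1-one
Product: 6 2-(3-methylbutanoyl)-4-(3-methylbut-2-en-1-yl)benzene-1,3,5-triyl triacetate
Conditions: Ac2O (5 equiv), pyridine, DMAP (cat.), CH2Cl2, 0 °C → rt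
Reagents that add atoms: acetic anhydride, CC(=O)OC(C)=O
Why: DMAP-catalysed O-acylation of all three phenols gives esters that should keep the ring from being oxidised in step 4 and can later be removed by base, so that acid never touches the epoxide.

Step 4
Reactants: 6 2-(3-methylbutanoyl)-4-(3-methylbut-2-en-1-yl)benzene-1,3,5-triyl triacetate
Product: 7 2-{[(2R)-3,3-dimethyloxiran-2-yl]methyl}-4-(3-methylbutanoyl)benzene-1,3,5-triyl triacetate
Conditions: 1,2:4,5-di-O-isopropylidene-β-D-erythro-2,3-hexodiulo-2,6-pyranose (D-fructose-derived Shi ketone, 0.5 equiv), KHSO5 (as 2KHSO5·KHSO4·K2SO4), K2CO3 (slow co-addition, pH ≈ 9.5), Bu4NHSO4, MeCN–CH2(OMe)2–aq. Na2B4O7, −5 °C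
Reagents that add atoms: potassium peroxymonosulfate (KHSO5), [K+].[O-]S(=O)(=O)OO
Why: In the Shi asymmetric epoxidation the dioxirane formed from the D-fructose-derived ketone and KHSO5 transfers oxygen to the electron-rich trisubstituted alkene through a spiro transition state that, for this ketone enantiomer and a 2-methylalk-2-ene, should give the (R)-epoxide, while the ester-deactivated arene is left alone.

Step 5
Reactants: 7 2-{[(2R)-3,3-dimethyloxiran-2-yl]methyl}-4-(3-methylbutanoyl)benzene-1,3,5-triyl triacetate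
Product: 9 1-[(2S)-4,6-dihydroxy-2-(2-hydroxypropan-2-yl)-2,3-dihydro-1-benzofuran-5-yl]-3-methylbutan-1-one, via triphenol epoxide 8 (not isolated)
Conditions: K2CO3 (0.5 equiv), MeOH, 0 °C → rt; aq. NaH2PO4
Reagents that add atoms: none
Why: Base-catalysed transesterification frees the phenols, and the monoanion, whose charge rests on the oxygen para to the ketone (the oxygen alkylated first in 2,4,6-trihydroxyaryl ketones) while the ortho hydroxyls stay protonated and hydrogen-bonded, should open the epoxide at its secondary carbon by a 5-exo-tet SN2 attack with inversion, turning the (R)-epoxide carbon into (S)-C2.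

Step 6
Reactants: 9 1-[(2S)-4,6-dihydroxy-2-(2-hydroxypropan-2-yl)-2,3-dihydro-1-benzofuran-5-yl]-3-methylbutan-1-one
Product: 11 1-[(2S)-4,6-dihydroxy-2-{2-[(triethylsilyl)oxy]propan-2-yl}-2,3-dihydro-1-benzofuran-5-yl]-3-methylbutan-1-one, via tris-silyl ether 10 (not isolated)
Conditions: TESOTf (4 equiv), 2,6-lutidine (6 equiv), CH2Cl2, −78 → 0 °C; then K2CO3 (0.2 equiv), MeOH, 0 °C
Reagents that add atoms: triethylsilyl trifluoromethanesulfonate, CC[Si](CC)(CC)OS(=O)(=O)C(F)(F)F
Why: Silylation with the silyl triflate reaches the hindered tertiary alcohol, and base-catalysed methanolysis should then remove only the far more labile aryl silyl ethers (selective desilylation), leaving the tertiary ether.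

Step 7
Reactants: 11 1-[(2S)-4,6-dihydroxy-2-{2-[(triethylsilyl)oxy]propan-2-yl}-2,3-dihydro-1-benzofuran-5-yl]-3-methylbutan-1-one; 4 prenyl bromide (2.4 equiv)
Product: 13 (2S,3aS)-6-hydroxy-5-(3-methylbutanoyl)-3a,7-bis(3-methylbut-2-en-1-yl)-2-{2-[(triethylsilyl)oxy]propan-2-yl}-3,3a-dihydro-1-benzofuran-4(2H)-one, via 7-prenyl dihydrobenzofuran 12 (not isolated)
Conditions: NaOMe (3 equiv), MeOH, −20 °C; 4 added slowly, −20 → 0 °C; aq. NH4Cl
Reagents that add atoms: none
Why: NaOMe converts 11 into its bis-phenoxide, whose carbon termini are C7 and C3a; SN2 attack of C7 on prenyl bromide and tautomerisation give aromatic 12 (bond C7–prenyl), and the bis-phenoxide of 12 then attacks a second bromide through the ring-fusion carbon C3a (bond C3a–prenyl), which ends aromaticity because C3a has no hydrogen to lose and leaves the cyclohexa-2,4-dienone as a chelated enolate at which alkylation should stop. The closest known reaction type is the alkylative dearomatisation of acylphloroglucinol phenoxides with allylic halides, by which dialkylated acylphloroglucinols are taken to geminally dialkylated dienones. No ring closes in this step. The new stereocentre C3a is controlled by C2: the CMe2OSiEt3 group occupies one face of the five-membered ring two atoms away, so the bromide should add to the other face and place the C3a prenyl group trans to it, which is the (3aS) configuration. The step needs C- over O-alkylation, which the hydrogen-bonding solvent and the soft allylic electrophile should secure, and C3a over the already prenylated C7, which the small, tied-back ring methylene at C3a should secure against the freely rotating prenyl chain that shields C7. Low temperature and slow addition of the bromide are chosen to keep the second alkylation under this steric control.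

Step 8
Reactants: 13 (2S,3aS)-6-hydroxy-5-(3-methylbutanoyl)-3a,7-bis(3-methylbut-2-en-1-yl)-2-{2-[(triethylsilyl)oxy]propan-2-yl}-3,3a-dihydro-1-benzofuran-4(2H)-one
Product: 14 (2S,3aS)-6-hydroxy-2-(2-hydroxypropan-2-yl)-5-(3-methylbutanoyl)-3a,7-bis(3-methylbut-2-en-1-yl)-3,3a-dihydro-1-benzofuran-4(2H)-one
Conditions: HF·pyridine, pyridine, THF, 0 °C → rt
Reagents that add atoms: none
Why: Fluoride-mediated desilylation, driven by the strong Si–F bond, should free the tertiary alcohol under buffered conditions that spare the prenyl groups, the enol ether and the β-triketone, and it touches no stereocentre.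

**Compound list**

1 | phloroglucinol | Oc1cc(O)cc(O)c1 | starting material
2 | isovaleryl chloride | CC(C)CC(=O)Cl | starting material
3 | 1-(2,4,6-trihydroxyphenyl)-3-methylbutan-1-one | CC(C)CC(=O)c1c(O)cc(O)cc1O | intermediate
4 | prenyl bromide | CC(C)=CCBr | starting material
5 | 1-[2,4,6-trihydroxy-3-(3-methylbut-2-en-1-yl)phenyl]-3-methylbutan-1-one | CC(C)CC(=O)c1c(O)cc(O)c(CC=C(C)C)c1O | intermediate
6 | 2-(3-methylbutanoyl)-4-(3-methylbut-2-en-1-yl)benzene-1,3,5-triyl triacetate | CC(C)CC(=O)c1c(OC(C)=O)cc(OC(C)=O)c(CC=C(C)C)c1OC(C)=O | intermediate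
7 | 2-{[(2R)-3,3-dimethyloxiran-2-yl]methyl}-4-(3-methylbutanoyl)benzene-1,3,5-triyl triacetate | CC(C)CC(=O)c1c(OC(C)=O)cc(OC(C)=O)c(C[C@H]2OC2(C)C)c1OC(C)=O | intermediate
8 | 1-(3-{[(2R)-3,3-dimethyloxiran-2-yl]methyl}-2,4,6-trihydroxyphenyl)-3-methylbutan-1-one (triphenol epoxide) | CC(C)CC(=O)c1c(O)cc(O)c(C[C@H]2OC2(C)C)c1O | intermediate
9 | 1-[(2S)-4,6-dihydroxy-2-(2-hydroxypropan-2-yl)-2,3-dihydro-1-benzofuran-5-yl]-3-methylbutan-1-one | CC(C)CC(=O)c1c(O)cc2O[C@H](C(C)(C)O)Cc2c1O | intermediate
10 | 1-[(2S)-4,6-bis[(triethylsilyl)oxy]-2-{2-[(triethylsilyl)oxy]propan-2-yl}-2,3-dihydro-1-benzofuran-5-yl]-3-methylbutan-1-one (tris-silyl ether) | CC(C)CC(=O)c1c(O[Si](CC)(CC)CC)cc2O[C@H](C(C)(C)O[Si](CC)(CC)CC)Cc2c1O[Si](CC)(CC)CC | intermediate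
11 | 1-[(2S)-4,6-dihydroxy-2-{2-[(triethylsilyl)oxy]propan-2-yl}-2,3-dihydro-1-benzofuran-5-yl]-3-methylbutan-1-one | CC(C)CC(=O)c1c(O)cc2O[C@H](C(C)(C)O[Si](CC)(CC)CC)Cc2c1O | intermediate
12 | 1-[(2S)-4,6-dihydroxy-7-(3-methylbut-2-en-1-yl)-2-{2-[(triethylsilyl)oxy]propan-2-yl}-2,3-dihydro-1-benzofuran-5-yl]-3-methylbutan-1-one (7-prenyl dihydrobenzofuran) | CC(C)CC(=O)c1c(O)c(CC=C(C)C)c2O[C@H](C(C)(C)O[Si](CC)(CC)CC)Cc2c1O | intermediate
13 | (2S,3aS)-6-hydroxy-5-(3-methylbutanoyl)-3a,7-bis(3-methylbut-2-en-1-yl)-2-{2-[(triethylsilyl)oxy]propan-2-yl}-3,3a-dihydro-1-benzofuran-4(2H)-one | CC(C)=CCC1=C2O[C@H](C(C)(C)O[Si](CC)(CC)CC)C[C@]2(CC=C(C)C)C(=O)C(C(=O)CC(C)C)=C1O | intermediate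
14 | (2S,3aS)-6-hydroxy-2-(2-hydroxypropan-2-yl)-5-(3-methylbutanoyl)-3a,7-bis(3-methylbut-2-en-1-yl)-3,3a-dihydro-1-benzofuran-4(2H)-one | CC(C)=CCC1=C2O[C@H](C(C)(C)O)C[C@]2(CC=C(C)C)C(=O)C(C(=O)CC(C)C)=C1O | target

**Count and risks**

Total steps: 8. Longest linear sequence: 8 steps (1 → 14).

Most likely to fail, in order:

1. Step 7. The second alkylation may turn to the already prenylated C7 or to a phenoxide oxygen instead of the ring-fusion carbon, and the bromide may approach both faces of C3a with little preference. The fallback delivers both prenyl groups intramolecularly by aromatic Claisen rearrangement, so that each new bond is placed by the oxygen it comes from.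
   - Setting out from 11, both phenols are etherified with 3-chloro-3-methylbut-1-yne (CuCl2 cat., DBU, MeCN, 0 °C) to the bis(2-methylbut-3-yn-2-yl) ether F1.
   - Semi-hydrogenation (H2, Pd/CaCO3 poisoned with Pb(OAc)2, quinoline, EtOAc) gives the bis(2-methylbut-3-en-2-yl) ether F2.
   - Warming F2 in toluene (60–100 °C) should bring about two [3,3] shifts. The O6 ether can reach only the free C7 and rearomatises. The O4 ether can reach only C3a, because its other ortho carbon carries the acyl group. Each shift turns the 1,1-dimethylallyl group into a normal prenyl group.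
   - The suprafacial shift to C3a is again expected on the face away from the C2 substituent. The route is rejoined at 13.

2. Step 5. The ring may close through an ortho oxygen (giving the angular isomer), or the epoxide may open at its tertiary carbon in a 6-endo mode. The fallback frees the para oxygen alone while the ortho oxygens stay acylated.
   - Setting out from 5, TIPSCl (1.05 equiv), imidazole, DMF, 0 °C should silylate the most acidic, non-chelated para hydroxyl to give the para-silyl ether F3.
   - Ac2O, pyridine, DMAP then gives the diacetate F4, and Shi epoxidation as in step 4 gives the (R)-epoxide F5.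
   - Bu4NF (1.0 equiv), THF, −20 °C removes the silyl group in a solvent that does not cleave the acetates. The single phenoxide closes the ring to the dihydrobenzofuran diacetate F6.
   - K2CO3 (cat.), MeOH then gives 9, where the route is rejoined.

3. Step 4. Acetates may be lost in the basic buffer with oxidation of the freed phenol, or oxygen transfer may show too little face selectivity. The fallback sets the stereocentre by asymmetric dihydroxylation under neutral conditions and then closes the epoxide.
   - Setting out from 6, Sharpless asymmetric dihydroxylation with K2OsO2(OH)4 (cat.), (DHQ)2PHAL and N-methylmorpholine N-oxide in acetone–H2O at 0 °C, with slow addition of 6, should give the (S)-diol F7.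
   - MsCl, Et3N, CH2Cl2, −20 °C sulfonylates only the secondary hydroxyl to give the mesylate F8.
   - DBU in CH2Cl2 lets the tertiary alkoxide displace the mesylate with inversion, which gives the (R)-epoxide 7, where the route is rejoined.

**Further compounds**

F1 | step 7 | 1-[(2S)-4,6-bis[(2-methylbut-3-yn-2-yl)oxy]-2-{2-[(triethylsilyl)oxy]propan-2-yl}-2,3-dihydro-1-benzofuran-5-yl]-3-methylbutan-1-one | CC(C)CC(=O)c1c(OC(C)(C)C#C)cc2O[C@H](C(C)(C)O[Si](CC)(CC)CC)Cc2c1OC(C)(C)C#C
F2 | step 7 | 1-[(2S)-4,6-bis[(2-methylbut-3-en-2-yl)oxy]-2-{2-[(triethylsilyl)oxy]propan-2-yl}-2,3-dihydro-1-benzofuran-5-yl]-3-methylbutan-1-one | CC(C)CC(=O)c1c(OC(C)(C)C=C)cc2O[C@H](C(C)(C)O[Si](CC)(CC)CC)Cc2c1OC(C)(C)C=C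
F3 | step 5 | 1-{2,6-dihydroxy-3-(3-methylbut-2-en-1-yl)-4-[(triisopropylsilyl)oxy]phenyl}-3-methylbutan-1-one | CC(C)CC(=O)c1c(O)cc(O[Si](C(C)C)(C(C)C)C(C)C)c(CC=C(C)C)c1O
F4 | step 5 | 2-(3-methylbutanoyl)-4-(3-methylbut-2-en-1-yl)-5-[(triisopropylsilyl)oxy]-1,3-phenylene diacetate | CC(C)CC(=O)c1c(OC(C)=O)cc(O[Si](C(C)C)(C(C)C)C(C)C)c(CC=C(C)C)c1OC(C)=O
F5 | step 5 | 4-{[(2R)-3,3-dimethyloxiran-2-yl]methyl}-2-(3-methylbutanoyl)-5-[(triisopropylsilyl)oxy]-1,3-phenylene diacetate | CC(C)CC(=O)c1c(OC(C)=O)cc(O[Si](C(C)C)(C(C)C)C(C)C)c(C[C@H]2OC2(C)C)c1OC(C)=O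
F6 | step 5 | (2S)-2-(2-hydroxypropan-2-yl)-5-(3-methylbutanoyl)-2,3-dihydro-1-benzofuran-4,6-diyl diacetate | CC(C)CC(=O)c1c(OC(C)=O)cc2O[C@H](C(C)(C)O)Cc2c1OC(C)=O
F7 | step 4 | 2-[(2S)-2,3-dihydroxy-3-methylbutyl]-4-(3-methylbutanoyl)benzene-1,3,5-triyl triacetate | CC(C)CC(=O)c1c(OC(C)=O)cc(OC(C)=O)c(C[C@H](O)C(C)(C)O)c1OC(C)=O
F8 | step 4 | 2-[(2S)-3-hydroxy-3-methyl-2-(methylsulfonyloxy)butyl]-4-(3-methylbutanoyl)benzene-1,3,5-triyl triacetate | CC(C)CC(=O)c1c(OC(C)=O)cc(OC(C)=O)c(C[C@H](OS(C)(=O)=O)C(C)(C)O)c1OC(C)=O
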